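The numbers of this flask are made up; the flask was simulated.

Count the reagent.

    starting material + reagent → target (k1 = 23 /M/s, Ea1 = 42.0 kJ/mol)
    second substrate + reagent → second product (k2 = 6.8 /M/s, Ea2 = 39.0 kJ/mol)
    third substrate + reagent → third product (k3 = 68 /M/s, Ea3 = 45.0 kJ/mol)
    2 reagent → homo dimer (k4 = 4.3 /M/s, Ea4 = 51.0 kJ/mol)
    target ⇌ isomer of the product (K5 = 0.65, k5 = 0.013 /s, Ea5 = 87.0 kJ/mol, ΔH5 = −72.0 kJ/mol)
    (constants at 20 °C)

| setting | zeta | delta | eta | beta |
|---|---|---|---|---|
| starting material | 2.0 mM | 2.0 mM | 2.0 mM | 2.0 mM |
| reagent | 1.80 mM | 1.80 mM | 1.80 mM | 1.80 mM |
| second substrate | 1.00 mM | 1.00 mM | 1.00 mM (fed, over 4.0 min) | 1.00 mM |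
| third substrate | 2.00 mM (fed, over 4.0 min) | 2.00 mM | 2.00 mM | 2.00 mM (fed, over 4.0 min) |
| temperature | 20 °C | 20 °C | 20 °C |  |
| time | 10 min | 10 min | 10 min | 10 min |
| remark | all else is in the flask from the start; the feed brings no volume worth counting | everything together at the start | all else is in the flask from the start; the feed brings no volume worth counting | the addition at 0 °C, then warmed to 20 °C; the feed brings no volume worth counting |

- two of one species on the left: rate k times its square, two consumed each time
- constants are those at 20 °C; use the activation energies and enthalpies for any other temperature

- the flask with the highest amount of target, in percent of the starting material charged ("all alike" if they lie within 1.5 percentage points) (zeta / delta / eta / beta / all alike)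
- final target, as a percentage of the starting material charged, in zeta
- final target, as a percentage of the starting material charged, in delta
- final target, as a percentage of the starting material charged, in eta
- final target, as a percentage of the starting material charged, in beta

We carry one quantity, the target share of the reagent, and build each flask up to it.

1. Main step alone. Reagent is the limiting reagent, 1.80 mM against 2.0 mM of starting material, so with this step by itself we reckon 90.0% of the charge as target.

2. Add the isomer of the product. The relaxation half-life, 0.350 min in delta, is short against 10 min, so we let target and isomer reach their equilibrium. Target keeps 60.6% of what was formed, and the ceiling becomes 54.5%.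

3. Add the competitors as a correction to that ceiling. Each path has a demand on reagent, a pseudo-first-order constant: its rate constant times its partner's charged concentration, with twice the constant times reagent for the homo dimer. The third substrate demands 0.136 /s, more than the 0.0460 /s of the starting material. At the start of delta the demands sum to 0.204 /s, so target receives 22.5% of the reagent used at that moment. This is the target share, the main step's demand over the sum of demands. Held over the whole reagent charge, that share puts the end of delta at 12.3%.

4. Feed the second substrate. In eta we drop its demand, which gives a share of 23.3% and an end target of 12.7%.

5. Feed the third substrate. In zeta the demands without it sum to 0.0683 /s, so the time constant of reagent at the start is about 14.6 s, short against 4.0 min. Over that time the feed brings 0.122 mM, and we count only that much as competitor. The share is 60.1%, which gives 32.8%.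

6. Chill the feed. At 0 °C in beta the constants fall to 6.51 /M/s for the main step, 2.11 /M/s for the second substrate, 17.6 /M/s for the third substrate and 0.929 /M/s for the homo dimer. The time constant of reagent in beta is now 54.1 s, longer than in zeta, so over that time the feed brings 0.451 mM. The share is 49.3%. Beta ends at 20 °C, so the same ceiling applies and gives 26.9%.

Our pick is zeta.

The forecast names zeta, with 32.5% in zeta, 15.1% in delta, 15.8% in eta and 29.5% in beta, holding that for the third substrate “feeding it slowly lets the starting material use the reagent first”.

The flasks give 33.2% in zeta, 15.0% in delta, 15.9% in eta and 28.7% in beta, so zeta leads.

Our reckoned share of 60.1% in zeta stands against 22.5% in delta, and in the gap in target two steps act together, each a part of the reason. Taking away the third-substrate step brings the difference between zeta and delta from 18 percentage points to 0 points, and taking away the backward run from isomer of the product brings it to 0.017 points. The share also serves a neighbour of delta charged with 0.45 mM of reagent. Its demands give 23.9%, hence 3.26% target, and that flask holds 3.42%.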